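The numbers of this flask are invented; what happens was integrated by code.

The ratio to hold in mind is nucleophiles spent per product made, and in this flask I reckon it near two.

    electrophile + nucleophile ⇌ acid set free + product (K1 = 0.30, k1 = 2.7 M⁻¹ min⁻¹)
    nucleophile + acid set free ⇌ protonated nucleophile, settled at all times (K2 = 17000 M⁻¹)
    nucleophile + acid set free ⇌ idle adduct A, settled at all times (K3 = 33 M⁻¹)
    electrophile + product ⇌ idle adduct B, settled at all times (K4 = 540 M⁻¹)

electrophile 0.020 M; nucleophile 0.0190 M; time 8.0 h

* part of the electrophile that has reacted at 8.0 h
* share of free nucleophile in free nucleophile and protonated nucleophile together, at 8.0 h

- percentages count the electrophile that a species holds: one idle adduct B counts as two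
- product is meant together with its idle adduct B
- acid set free is meant together with its idle adduct A
- in an amount of product, one idle adduct B counts as one product
- what has gone from electrophile into another species counts as reacted, even if it can come back
- run time (flask): 8.0 h

Work in powers of ten and climb from fast to slow. The balances come first, and you may take them as instant. The constant for acid set free meeting nucleophile, times the nucleophile charged, is 320, about 2.51 powers of ten, against 0.63 for idle adduct A. So I take acid set free to go to protonated nucleophile rather than to idle adduct A, and one product to cost about two nucleophiles. Call the two-for-one amount h the nucleophile charged divided by two, 0.00950 M: the product you should expect, idle adduct B counted.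

The next rung is electrophile + nucleophile ⇌ acid set free + product (K1 = 0.30, k1 = 2.7 M⁻¹ min⁻¹) itself, whose time, the inverse of its rate constant times the electrophile charged, is 18.5 min. Out of h, idle adduct B then takes its share. Solving its balance gives 0.00650 M of adduct, free electrophile 0.00400 M, and so 80.0% reacted. The last rung is the loss of free nucleophile, whose time, the inverse of twice the forward rate constant times that free electrophile, is about 46.2 min, and 8.0 h holds 10.4 of those, so I read the end as balance. Multiplying the constants of the first two steps gives 5100 M⁻¹, which, with protonated nucleophile taken as h, puts free nucleophile at 0.00118 M and its share at 11.1%. That free nucleophile was not allowed for in h, so I take h as a little high.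

The forecast says 78.4% and 10.8%, a little below my figures, on the ground that the acid “ties up nearly one nucleophile as its protonated form for each one that reacts”.

The simulation gives 78.4% reacted and a share of 10.7%. At 8.00 h this flask holds product, idle adduct B counted, of 46.1% of the electrophile charged, where h gives 47.5%. Now take a second flask, like this one but charged with 0.0076 M of nucleophile. There h becomes 0.00380 M, and the same balance gives 35.6% reacted. That flask gives 39.8%, with product at 21.3% against 19.0% from h, and 0.00109 M of acid set free stands in it at its end.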